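**One-step world.** Start from a flask with a single step: free monomer joins a living end. Free monomer then falls pseudo-first-order, and the fraction lost follows from the time integral of the living-end concentration L. Use that to choose the next charge: summer or spring.

all flasks: initiator 3.0 mM; impurity 0.92 mM; time 6.0 h
- summer: free monomer 0.030 M
- spring: free monomer 0.12 M

    free monomer + initiator → living end + monomer in chains (k1 = 0.20 /M/s)
    free monomer + living end → monomer in chains + living end, rate k2*[living end]*[free monomer] (k2 = 0.13 /M/s)
    initiator + impurity → spent initiator A (k3 = 9.4 /M/s)
    2 free monomer → self-condensation product (k4 = 4.0 × 10⁻⁵ /M/s)
    2 living end → dead end B (k5 = 4.8 /M/s)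

- percentages count the free monomer that a species holds: one self-condensation product counts as two
- a step written with two of one species runs at k times the square of its concentration and takes two of it each time
- the average divides the monomer in chains by the number of chains begun, living and dead together
- run time (summer): 6.0 h

1. which of the two ends with the longer chains by the average number of monomer units in a chain (chains begun, living or dead) ("neither" if they lie within 10%) (summer / spring / neither)
2. average number of monomer units in a chain (chains begun, living or dead) at the end, summer
3. average number of monomer units in a chain (chains begun, living or dead) at the end, spring

**Chains begun.** Let C be the chains begun, N the initiator charge, Y the impurity charge and M the free monomer charge. Initiator splits between free monomer and impurity. Let r be the initiation constant times M, over the impurity constant: 0.638 mM for summer, 2.55 mM for spring. Hold M fixed and integrate the split. The impurity left, z, obeys z = Y·exp(−(N − Y + z)/r), and C = N − Y + z. Iterate twice. Summer gives 2.11 mM, spring 2.43 mM.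

**The reach.** Take kp = 0.13 /M/s and kt = 4.8 /M/s. Living ends die in pairs, on a time 1/(2kt·C), which is 49.3 s in summer. Initiator's half-life by the impurity step alone is 1.3 min in summer, longer than that, so initiation and termination overlap in time. Start L at C at time zero anyway, as a rough estimate, and integrate. The reach, R = kp∫L dt ≈ (kp/2kt)·ln(1 + 2kt·C·t), is roughly the fraction of free monomer taken by growth. C sits inside a logarithm, so freeze R. Summer gives 0.0824, spring 0.0843, though M differs by a factor of 4.00.

**The decision.** Each chain starts with one unit, so the average is 1 + R·M/C. My reckoning gives 2.17 for summer and 5.17 for spring. Charge spring.

**The check.** The forecast names spring, with 2.3 for summer and 5 for spring, slightly apart from my figures, and it reasons that “Living ends then decay by second-order termination”. The flasks give spring: 2.26 for summer, 5.05 for spring.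

**Why spring.** Spring's longer chains come mainly from its higher monomer charge: given summer's charge, spring's average falls from 5.05 to 2.26. Monomer in chains, less chains begun, reads as a reach of 0.0889 in summer and 0.0820 in spring. Now take summer with 0.0037 M of impurity. Its dead end B, two chains each, gives 0.635 mM begun, a reach of 0.0662 and a reckoned average of 4.13; that flask gives 4.00.

The numbers were chosen freely; the flask was simulated.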